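- I began with the east and south-west runs. At 21.6 mM of Ptn their percent curves ran close (16.1 % and 17.1 % at 50.0 min, 8.8 % and 7.1 % at 20.0 min), so I read one mean curve from them.

| flask | Sub | Ptn | remark | time | volume of the second phase over the first |
|---|---|---|---|---|---|
| east | 9 mM | 21.6 mM | run made earlier |  |  |
| south-west | 14 mM | 21.6 mM | run made earlier |  |  |
| south-east | 18 mM | 43 mM | run made earlier |  |  |
| flask | 18 mM | 21.6 mM |  | 1.0 h | 2.0 |
- east (time / min: Sub.Ptn2 / %): 2.50: 0; 8.00: 2.3; 15.0: 6.1; 20.0: 8.8; 30.0: 11.7; 40.0: 14.2; 50.0: 16.1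
- south-west (time / min: Sub.Ptn2 / %): 4.00: 1.2; 6.00: 2.3; 8.00: 3.4; 15.0: 5.8; 20.0: 7.1; 30.0: 11.9; 50.0: 17.1
- south-east (time / min: Sub.Ptn2 / %): 4.00: 1.5; 12.0: 7.0; 20.0: 13.8; 30.0: 18.3; 50.0: 22.1

(readings scatter by 0.5 percentage points)
- in the second phase: Ptn; everything else is in the first
- charges count per volume of the first phase; a concentration in a rate is the amount of a species over the volume of its own phase; every rate counts per litre of the first phase
- what was read earlier has a scatter of 0.5 percentage points, one standard deviation
- on the list of suspects stand: Ptn2 <-> Ptn; Sub + Ptn2 -> Sub.Ptn2; Ptn2 + Sub.Ptn2 -> Sdp; Sub.Ptn2 <-> Sdp2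
- the earlier runs hold the two phases in the same ratio of volumes as the flask asked about
- amount of Sub.Ptn2 at 1.0 h, in percent of the Sub charged
- the change that raises the amount of Sub.Ptn2 at 1.0 h, in percent of the Sub charged most ("none" if none brings more than 2 percentage points) (Sunday's / Thursday's / none)
- amount of Sub.Ptn2 at 1.0 h, in percent of the Sub charged, after Thursday's
- Sunday's: doubling the transfer coefficient of Ptn, all else as stated
- Thursday's: doubling the amount of Ptn, all else as stated
- The mean slope of Sub.Ptn2 fell from 0.00407 min⁻¹ of the charge between 8.00 min and 30.0 min to 0.00240 min⁻¹ afterwards, as the amount held rose.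
- I wrote net slope = start slope − loss chance × amount held. The loss chance, taken as the share of the held product that the curve gives up per minute, is a pseudo-first-order constant read from the bend, with the whole bend counted as loss: 0.0243 min⁻¹.
- This drew my curve: a start slope of 0.00585 min⁻¹, a knee near 41.2 min, and a level of 24.1 %, all carrying the scatter of the readings.
- From the mean of 16.6 %, my step to 1.0 h gave 18.4 % for the flask.
- The forecast gave 18.8 %, chose Thursday's and put the amount after that change at 23.3 %, holding that “Thursday's change essentially reproduces the south-east run”. My figure stood below its 18.8 %.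

- The flask gave 17.2 %, and Thursday's gave 24.0 %, a gain of 6.8 percentage points against 0.5 points for Sunday's.

    Ptn2 ⇌ Ptn, rate k1*([Ptn2] - [Ptn]/K1) per volume of the first phase (partition coefficient = 1.10, kL = 0.00273 s⁻¹)
    Sub + Ptn2 → Sub.Ptn2 (k = 0.0146 M⁻¹ s⁻¹)
    Ptn2 + Sub.Ptn2 → Sdp (k = 0.0245 M⁻¹ s⁻¹)
    Sub.Ptn2 ⇌ Sdp2 (K = 2.00, k = 6.42 × 10⁻⁵ s⁻¹)

- The east flask taken to 1.0 h gives 18.2 %, and raising its Sub to 18 mM gives 17.2 %. A run would overturn the choice by showing Sunday's gain above Thursday's, or Thursday's gain under 2 points. In the south-east run the loss chance read 0.0443 min⁻¹, about twice the first, and the same step from 22.1 %, taken to 1.0 h with that run's 43 mM of Ptn standing in for Thursday's 43.2 mM, reached 23.2 % against the 24.0 % of Thursday's flask.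

The runs were computed for substances that don't exist, noise included.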